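**Retrosynthetic overview**
- Feature: on the oxolane ring, the carbinol carbon (on C3) and the benzylic CH2 carbon (on C4) are cis substituents of adjacent ring carbons. A temporary bond between these two exocyclic carbons gives a cyclobutane cis-fused across C3–C4. That is a 3-oxabicyclo[3.2.0]heptane whose five-membered part is 2,5-dihydrofuran.
- Target ⇒ (desilylation, reagent-controlled C=O reduction) cis-3-aroyl-4-benzyloxolane ⇒ (reconnect the aroyl carbon to the ArCH2 carbon) 6,7-diaryl-3-oxabicyclo[3.2.0]heptan-6-ol ⇒ (arylcerium addition) 7-aryl-3-oxabicyclo[3.2.0]heptan-6-one.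
- Cyclobutanone ⇒ [2+2] cycloaddition of 2,5-dihydrofuran with the aryl keteniminium ion of a homovanillic amide that carries C2-symmetric 2,5-dimethylpyrrolidine.
- Ring order: the oxolane is bought as the alkene. The cyclobutane is the only ring built (step 3), and it is opened again (step 6) once it has fixed the cis relationship.

Key step: step 3

Assumption: one enantiomer of the auxiliary is taken to favour the (1S,5R) ring fusion; the sense of induction is not established for this alkene, so it is checked on the cyclobutanone, and whichever of the two equally available enantiomers leads to that fusion is used in step 2.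

Step 1
Reactants: 1 homovanillic acid
Product: 3 2-[4-(tert-butyldimethylsilyloxy)-3-methoxyphenyl]acetic acid, via bis-silylated homovanillic acid 2 (not isolated)
Conditions: TBSCl (2.3 equiv), imidazole (5 equiv), DMF, rt; then AcOH/THF/H2O, rt
Reagents that add atoms: tert-butyldimethylsilyl chloride, C[Si](C)(Cl)C(C)(C)C
Why: Imidazole-promoted silylation caps both the phenol and the carboxylic acid, and the much more labile silyl ester of 2 is then hydrolysed selectively by aqueous acetic acid while the aryl silyl ether stays in place.

Step 2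
Reactants: 3 2-[4-(tert-butyldimethylsilyloxy)-3-methoxyphenyl]acetic acid; 4 trans-2,5-dimethylpyrrolidine (the enantiomer found to give 11 in step 3)
Product: 6 2-[4-(tert-butyldimethylsilyloxy)-3-methoxyphenyl]-1-(trans-2,5-dimethylpyrrolidin-1-yl)ethan-1-one, via arylacetyl chloride 5 (not isolated)
Conditions: (COCl)2, cat. DMF, CH2Cl2, 0 °C → rt, concentrate; then 4, Et3N, CH2Cl2, 0 °C → rt
Reagents that add atoms: oxalyl chloride, O=C(Cl)C(=O)Cl (chlorine of 5 only; no reagent atom stays in 6)
Why: Conversion into the acyl chloride (DMF-catalysed, Vilsmeier-type activation) followed by N-acylation is the dependable way to acylate this hindered secondary amine, and the two stereocentres of the amine are not involved.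

Step 3
Reactants: 6 2-[4-(tert-butyldimethylsilyloxy)-3-methoxyphenyl]-1-(trans-2,5-dimethylpyrrolidin-1-yl)ethan-1-one; 7 2,5-dihydrofuran
Product: 11 (1S,5R)-7-[4-(tert-butyldimethylsilyloxy)-3-methoxyphenyl]-3-oxabicyclo[3.2.0]heptan-6-one (cis-fused; C7 as either epimer), via O-triflyliminium triflate 8 (not isolated), via keteniminium triflate 9 (not isolated), via cyclobutaniminium triflate 10 (not isolated)
Conditions: Tf2O (1.1 equiv), ClCH2CH2Cl, −20 °C; then 7 (5 equiv), 2,4,6-collidine (1.2 equiv), −20 → 60 °C; then H2O, 60 °C; NaOH on the aqueous layer returns 4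
Reagents that add atoms: water, O (carbonyl oxygen of 11); triflic anhydride, O=S(=O)(OS(=O)(=O)C(F)(F)F)C(F)(F)F (triflyl group and counter-ion of 8, 9 and 10 only)
Why: Tf2O turns amide 6 into the O-triflyliminium salt 8 before the alkene is present, so that no free anhydride meets the ether oxygen of 7, and collidine then removes the benzylic proton while triflate departs to give the linear keteniminium ion 9. The step is the keteniminium–alkene [2+2] cycloaddition known for cyclopentene and cyclohexene with amides of C2-symmetric 2,5-dimethylpyrrolidine: the alkene attacks the central carbon of 9 in the plane of the ArCH terminus on the side of its hydrogen (C5–C6 bond), and the developing cationic centre is captured at once by the enamine carbon (C1–C7 bond). The cyclobutane is thus closed by an intermolecular, strongly asynchronous [2+2] addition in which both bonds form on the same face of a Z-alkene held in a five-membered ring, so the C1/C5 fusion can only be cis. The absolute configuration at C1 and C5, that is the orientation of the unsymmetrical keteniminium ion across the symmetrical alkene, is decided by the pyrrolidinium methyl group that projects onto the attacked face and blocks one of the two placements of the heterocycle, whereas C7 is uncontrolled, may epimerise during hydrolysis and is erased in step 6. The step needs chemoselectivity for the alkene over the electron-rich arene and the ether oxygen, secured by the excess of cheap 7 and the reversibility of attack through oxygen, and it needs ring closure to outrun a 1,2-hydride shift to an oxocarbenium ion, which the stereospecificity known for this cycloaddition supports. Water finally hydrolyses iminium salt 10 to ketone 11, whose ring-fusion carbon C5 cannot epimerise inside the bicycle, and releases the auxiliary for recovery.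

Step 4
Reactants: 12 4-bromo-2-methoxyphenol
Product: 13 (4-bromo-2-methoxyphenoxy)(tert-butyl)dimethylsilane
Conditions: TBSCl, imidazole, DMF, rt
Reagents that add atoms: tert-butyldimethylsilyl chloride, C[Si](C)(Cl)C(C)(C)C
Why: Routine imidazole-promoted O-silylation of a phenol, which masks the acidic proton before the bromine–lithium exchange of step 5.

Step 5
Reactants: 13 (4-bromo-2-methoxyphenoxy)(tert-butyl)dimethylsilane; 11 (1S,5R)-7-aryl-3-oxabicyclo[3.2.0]heptan-6-one
Product: 16 (1S,5R)-6,7-bis[4-(tert-butyldimethylsilyloxy)-3-methoxyphenyl]-3-oxabicyclo[3.2.0]heptan-6-ol (C6 and C7 as formed), via aryllithium 14 (not isolated), via arylcerium dichloride 15 (not isolated)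
Conditions: 13 (1.6 equiv), n-BuLi, THF, −78 °C; anhydrous CeCl3 (THF slurry), −78 °C; then 11, −78 °C; aq. NH4Cl
Reagents that add atoms: n-butyllithium, [Li]CCCC (lithium of 14 only); cerium trichloride, Cl[Ce](Cl)Cl (cerium and chlorine of 15 only; no reagent atom stays in 16)
Why: Bromine–lithium exchange and transmetalation give a weakly basic, strongly oxophilic organocerium reagent that undergoes 1,2-addition to the strained but easily enolised alpha-aryl cyclobutanone instead of deprotonating it (organocerium carbonyl addition); attack is expected on the convex face, but the configuration at the new carbinol carbon C6 is irrelevant because C6 becomes a carbonyl carbon again in step 6.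

Step 6
Reactants: 16 (1S,5R)-6,7-diaryl-3-oxabicyclo[3.2.0]heptan-6-ol
Product: 17 [4-(tert-butyldimethylsilyloxy)-3-methoxyphenyl]{(3R,4S)-4-[[4-(tert-butyldimethylsilyloxy)-3-methoxyphenyl]methyl]oxolan-3-yl}methanone (cis)
Conditions: [Ir(dF(CF3)ppy)2(5,5'-d(CF3)bpy)]PF6 (2 mol %), PhSH (25 mol %), 2,4,6-collidine (3 equiv), CH2Cl2, blue LEDs, rt; filtration through neutral silica, used at once
Reagents that add atoms: none
Why: Redox-neutral photocatalytic ring opening of a 1-aryl cycloalkanol by proton-coupled electron transfer: the excited iridium complex oxidises the electron-rich arene on C6, collidine accepts the hydroxyl proton to give the alkoxy radical, strain-releasing beta-scission breaks C6–C7 toward the secondary benzylic radical rather than C5–C6 toward an unstabilised one, thiophenol delivers the hydrogen atom, and since the medium holds nothing more basic than collidine the now epimerisable C3 of the oxolane should keep its cis relationship to C4 while the stereocentres C6 and C7 vanish.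

Step 7
Reactants: 17 cis-(3R,4S) aryl ketone
Product: 18 (S)-[4-(tert-butyldimethylsilyloxy)-3-methoxyphenyl]{(3R,4S)-4-[[4-(tert-butyldimethylsilyloxy)-3-methoxyphenyl]methyl]oxolan-3-yl}methanol
Conditions: (R)-2-methyl-CBS-oxazaborolidine (0.5 equiv), BH3·SMe2 (1.0 equiv), THF, −20 °C; MeOH quench
Reagents that add atoms: none
Why: Corey–Bakshi–Shibata reduction: with the aryl group in the position of the large substituent the (R)-oxazaborolidine–borane complex delivers hydride to the Re face of the ketone and sets the (S)-carbinol, the Felkin–Anh preference of the substrate (C4 of the oxolane as the large group) points to the same face, and the non-basic medium leaves C3 untouched.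

Step 8
Reactants: 18 bis-silyl ether of the target
Product: 19 4-[(S)-hydroxy{(3R,4S)-4-[(4-hydroxy-3-methoxyphenyl)methyl]oxolan-3-yl}methyl]-2-methoxyphenol (target)
Conditions: TBAF (2.5 equiv), AcOH (2.5 equiv), THF, 0 °C
Reagents that add atoms: none
Why: Fluoride-mediated desilylation cleaves both aryl silyl ethers, and the acetic acid buffer keeps the liberated 4-hydroxybenzylic alcohol from ionising to a quinone methide, so the carbinol configuration and the cis ring substitution are kept.

**Compound list**
1 | homovanillic acid | COc1cc(CC(=O)O)ccc1O | starting material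
2 | tert-butyldimethylsilyl 2-[4-(tert-butyldimethylsilyloxy)-3-methoxyphenyl]acetate | COc1cc(CC(=O)O[Si](C)(C)C(C)(C)C)ccc1O[Si](C)(C)C(C)(C)C | intermediate
3 | 2-[4-(tert-butyldimethylsilyloxy)-3-methoxyphenyl]acetic acid | COc1cc(CC(=O)O)ccc1O[Si](C)(C)C(C)(C)C | intermediate
4 | trans-2,5-dimethylpyrrolidine (one enantiomer; its configuration is not encoded in the SMILES of 4, 6 and 8–10) | CC1CCC(C)N1 | starting material
5 | 2-[4-(tert-butyldimethylsilyloxy)-3-methoxyphenyl]acetyl chloride | COc1cc(CC(=O)Cl)ccc1O[Si](C)(C)C(C)(C)C | intermediate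
6 | 2-[4-(tert-butyldimethylsilyloxy)-3-methoxyphenyl]-1-(trans-2,5-dimethylpyrrolidin-1-yl)ethan-1-one | COc1cc(CC(=O)N2C(C)CCC2C)ccc1O[Si](C)(C)C(C)(C)C | intermediate
7 | 2,5-dihydrofuran | C1C=CCO1 | starting material
8 | 1-{2-aryl-1-[(trifluoromethylsulfonyl)oxy]ethylidene}-trans-2,5-dimethylpyrrolidinium triflate | COc1cc(CC(OS(=O)(=O)C(F)(F)F)=[N+]2C(C)CCC2C)ccc1O[Si](C)(C)C(C)(C)C.[O-]S(=O)(=O)C(F)(F)F | intermediate
9 | 1-(2-arylethenylidene)-trans-2,5-dimethylpyrrolidinium triflate (keteniminium salt) | COc1cc(C=C=[N+]2C(C)CCC2C)ccc1O[Si](C)(C)C(C)(C)C.[O-]S(=O)(=O)C(F)(F)F | intermediate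
10 | 1-[7-aryl-3-oxabicyclo[3.2.0]heptan-6-ylidene]-trans-2,5-dimethylpyrrolidinium triflate, cis-fused, C1 and C5 arranged in space as in 11 | CC3CCC(C)[N+]3=C1C(c4ccc(O[Si](C)(C)C(C)(C)C)c(OC)c4)[C@@H]2COC[C@H]12.[O-]S(=O)(=O)C(F)(F)F | intermediate
11 | (1S,5R)-7-[4-(tert-butyldimethylsilyloxy)-3-methoxyphenyl]-3-oxabicyclo[3.2.0]heptan-6-one, C7 as either epimer | O=C1C(c2ccc(O[Si](C)(C)C(C)(C)C)c(OC)c2)[C@@H]2COC[C@H]12 | intermediate
12 | 4-bromo-2-methoxyphenol | COc1cc(Br)ccc1O | starting material
13 | (4-bromo-2-methoxyphenoxy)(tert-butyl)dimethylsilane | COc1cc(Br)ccc1O[Si](C)(C)C(C)(C)C | intermediate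
14 | [4-(tert-butyldimethylsilyloxy)-3-methoxyphenyl]lithium | COc1cc([Li])ccc1O[Si](C)(C)C(C)(C)C | intermediate
15 | [4-(tert-butyldimethylsilyloxy)-3-methoxyphenyl]cerium dichloride | COc1cc([Ce](Cl)Cl)ccc1O[Si](C)(C)C(C)(C)C | intermediate
16 | (1S,5R)-6,7-bis[4-(tert-butyldimethylsilyloxy)-3-methoxyphenyl]-3-oxabicyclo[3.2.0]heptan-6-ol, C6 and C7 unassigned | OC1(c2ccc(O[Si](C)(C)C(C)(C)C)c(OC)c2)C(c2ccc(O[Si](C)(C)C(C)(C)C)c(OC)c2)[C@@H]2COC[C@H]12 | intermediate
17 | [4-(tert-butyldimethylsilyloxy)-3-methoxyphenyl]{(3R,4S)-4-[[4-(tert-butyldimethylsilyloxy)-3-methoxyphenyl]methyl]oxolan-3-yl}methanone | COc1cc(C[C@@H]2COC[C@@H]2C(=O)c2ccc(O[Si](C)(C)C(C)(C)C)c(OC)c2)ccc1O[Si](C)(C)C(C)(C)C | intermediate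
18 | (S)-[4-(tert-butyldimethylsilyloxy)-3-methoxyphenyl]{(3R,4S)-4-[[4-(tert-butyldimethylsilyloxy)-3-methoxyphenyl]methyl]oxolan-3-yl}methanol | COc1cc(C[C@@H]2COC[C@@H]2[C@H](O)c2ccc(O[Si](C)(C)C(C)(C)C)c(OC)c2)ccc1O[Si](C)(C)C(C)(C)C | intermediate
19 | 4-[(S)-hydroxy{(3R,4S)-4-[(4-hydroxy-3-methoxyphenyl)methyl]oxolan-3-yl}methyl]-2-methoxyphenol | COc1cc(C[C@@H]2COC[C@@H]2[C@H](O)c2ccc(O)c(OC)c2)ccc1O | target

Total step count: 8. Longest linear sequence: 7 (steps 1, 2, 3, 5, 6, 7, 8); step 4 is a one-step side branch.

**Steps most likely to fail**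

**Step 3.**
- Risk: the hindered pyrrolidinium may discriminate poorly between the two orientations of the symmetrical alkene, which would lower the enantiomeric purity. The allylic oxygen also slows the addition, so self-condensation of the keteniminium ion or a hydride shift in the developing cation may compete.
- Fallback (auxiliary control is replaced by resolution): acid chloride 5 is coupled with pyrrolidine (Et3N, CH2Cl2) to give the unhindered amide 2-[4-(tert-butyldimethylsilyloxy)-3-methoxyphenyl]-1-(pyrrolidin-1-yl)ethan-1-one F1. Its smaller and more reactive keteniminium ion is added to 7 under the conditions of step 3. Hydrolysis should give the racemic cis-fused cyclobutanone, that is 11 together with its (1R,5S) mirror image F2. C7 is equilibrated to the exo-aryl epimer with Et3N, and the enantiomers are separated by preparative chromatography on a chiral stationary phase. The route is rejoined at 11.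

**Step 6.**
- Risk: back electron transfer or desilylation of the arene radical cation may outrun activation of the O–H bond. Part of the alkoxy radical may break C5–C6. The cis ketone may drift to the trans isomer through enolisation on long exposure to base or silica.
- Fallback (oxygen insertion and hydrogenolysis replace the radical scission, and steps 5 and 6 are bypassed): it sets out from 11. Baeyer–Villiger oxidation (mCPBA, NaHCO3, CH2Cl2, 0 °C), in which the electron-rich benzylic carbon C7 should migrate, gives the cis-fused lactone (3aS,6aR)-3-[4-(tert-butyldimethylsilyloxy)-3-methoxyphenyl]tetrahydro-1H,3H-furo[3,4-c]furan-1-one F3. Hydrogenolysis of its benzylic C–O bond (H2, Pd/C, EtOAc/AcOH) gives (3R,4S)-4-[[4-(tert-butyldimethylsilyloxy)-3-methoxyphenyl]methyl]oxolane-3-carboxylic acid F4. Coupling with MeNHOMe·HCl (EDC·HCl, N-methylmorpholine, CH2Cl2, 0 °C) gives the corresponding N-methoxy-N-methylamide F5. Aryllithium 14, made from 13 as in step 5, is added at −78 °C (Weinreb ketone synthesis), and the route is rejoined at 17.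

**Step 7.**
- Risk: the branched oxolanyl group may compete with the aryl group for the position of the large substituent in the oxazaborolidine complex, which would erode facial selectivity. The electron-rich ketone also reacts slowly, which leaves room for uncatalysed borane reduction.
- Fallback (substrate control, separation and recycling replace reagent control): it sets out from 17. Luche reduction (NaBH4, CeCl3·7H2O, MeOH, −78 °C) follows the Felkin–Anh preference without enolising C3. Compound 18 is separated by chromatography from its (R)-carbinol epimer F6. F6 is returned to 17 by Dess–Martin oxidation and reduced again. The route is rejoined at 18.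

**Further compounds**
F1 | step 3 | 2-[4-(tert-butyldimethylsilyloxy)-3-methoxyphenyl]-1-(pyrrolidin-1-yl)ethan-1-one | COc1cc(CC(=O)N2CCCC2)ccc1O[Si](C)(C)C(C)(C)C
F2 | step 3 | (1R,5S)-7-[4-(tert-butyldimethylsilyloxy)-3-methoxyphenyl]-3-oxabicyclo[3.2.0]heptan-6-one | O=C1C(c2ccc(O[Si](C)(C)C(C)(C)C)c(OC)c2)[C@H]2COC[C@@H]12
F3 | step 6 | (3aS,6aR)-3-[4-(tert-butyldimethylsilyloxy)-3-methoxyphenyl]tetrahydro-1H,3H-furo[3,4-c]furan-1-one | O=C1OC(c2ccc(O[Si](C)(C)C(C)(C)C)c(OC)c2)[C@@H]2COC[C@H]12
F4 | step 6 | (3R,4S)-4-[[4-(tert-butyldimethylsilyloxy)-3-methoxyphenyl]methyl]oxolane-3-carboxylic acid | COc1cc(C[C@@H]2COC[C@@H]2C(=O)O)ccc1O[Si](C)(C)C(C)(C)C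
F5 | step 6 | (3R,4S)-4-[[4-(tert-butyldimethylsilyloxy)-3-methoxyphenyl]methyl]-N-methoxy-N-methyloxolane-3-carboxamide | COc1cc(C[C@@H]2COC[C@@H]2C(=O)N(C)OC)ccc1O[Si](C)(C)C(C)(C)C
F6 | step 7 | (R)-[4-(tert-butyldimethylsilyloxy)-3-methoxyphenyl]{(3R,4S)-4-[[4-(tert-butyldimethylsilyloxy)-3-methoxyphenyl]methyl]oxolan-3-yl}methanol | COc1cc(C[C@@H]2COC[C@@H]2[C@@H](O)c2ccc(O[Si](C)(C)C(C)(C)C)c(OC)c2)ccc1O[Si](C)(C)C(C)(C)C
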